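## Retrosynthetic overview

- Target 22 comes from Z-cyclononenol 21 by hydroxyl-directed epoxidation (C-8/C-9); 21 comes from bicyclic lactone 19 by acidic deprotection and a δ-lactone → butenolide switch.
- 19 comes from diene 18 by ring-closing metathesis (nine-membered ring, Z-C-8=C-9) on a temporary six-membered lactone template; 18 comes from aldehyde 16 by reduction and lactonisation.
- Key C–O bond: 16 comes from alcohol 14 and dienylboronate 12 by copper-catalysed O-dienylation followed by a Claisen shift, which forms C-4a–C-11a, relays the C-12 configuration to C-4a and C-11a, and sets Z-C-4=C-12.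
- 14 comes from ynoate 9 and aldehyde 4 by vinylalumination; 9 is made from (S)-linalool, 4 from 2,3-O-isopropylidene-D-erythronolactone, 12 from pent-4-enal.
- Ring order: δ-lactone (template) → nine-membered carbocycle → butenolide → epoxide.

Assumption: (S)-(+)-linalool is bought in high enantiomeric purity; atom labels follow xenicane numbering (C-1 = CH2OH carbon, C-3 = lactone carbonyl, C-4a/C-11a = ring carbons bearing butenolide and CH2OH, C-7 = carbinol, C-8/C-9 = epoxide, C-11 = methylidene carbon, C-12 to C-15 = side chain).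

## Route

Step 1
Reactants: 1 2,3-O-isopropylidene-D-erythronolactone
Product: 2 acetonide diol 2-[(4R,5R)-5-(hydroxymethyl)-2,2-dimethyl-1,3-dioxolan-4-yl]propan-2-ol
Conditions: MeMgBr (3 equiv), THF, 0 °C to rt; aq. NH4Cl
Reagents that add atoms: methylmagnesium bromide, C[Mg]Br
Why: Double Grignard addition to the lactone carbonyl builds the C-15 tertiary carbinol and frees the primary alcohol, while C-13 and C-14 (both R) come unchanged from the chiral pool.

Step 2
Reactants: 2 acetonide diol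
Product: 3 bis(triethylsilyl) ether of 2
Conditions: Et3SiOTf (2.4 equiv), 2,6-lutidine, CH2Cl2, −20 to 0 °C
Reagents that add atoms: triethylsilyl trifluoromethanesulfonate, CC[Si](CC)(CC)OS(=O)(=O)C(F)(F)F
Why: Silyl triflate/lutidine silylation caps both hydroxyls, the triflate being needed for the tertiary one.

Step 3
Reactants: 3 bis(triethylsilyl) ether
Product: 4 (4S,5R)-2,2-dimethyl-5-[2-(triethylsilyloxy)propan-2-yl]-1,3-dioxolane-4-carbaldehyde
Conditions: (COCl)2, DMSO, CH2Cl2, −78 to −30 °C; i-Pr2NEt, −78 to 0 °C; used crude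
Reagents that add atoms: none
Why: Swern oxidation converts a primary triethylsilyl ether directly into the aldehyde (chlorosulfonium attack on the ether oxygen, loss of Et3SiCl) while the tertiary silyl ether and acetonide are inert; the hindered base and low temperature limit epimerisation of the cis-dioxolane aldehyde.

Step 4
Reactants: 5 (S)-(+)-linalool
Product: 6 (S)-linalool triethylsilyl ether
Conditions: Et3SiOTf, 2,6-lutidine, CH2Cl2, 0 °C
Reagents that add atoms: triethylsilyl trifluoromethanesulfonate, CC[Si](CC)(CC)OS(=O)(=O)C(F)(F)F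
Why: Silylation of the tertiary allylic alcohol (future C-7, S) prevents later oxa-Michael and lactol chemistry.

Step 5
Reactants: 6 (S)-linalool triethylsilyl ether
Product: 7 (4S)-4-methyl-4-(triethylsilyloxy)hex-5-enal
Conditions: O3 (1 equiv, Sudan Red 7B end point), CH2Cl2, −78 °C; Me2S, −78 °C to rt
Reagents that add atoms: ozone, [O-][O+]=O
Why: Ozonolysis is chemoselective for the electron-rich trisubstituted alkene over the hindered vinyl group next to the silyloxy carbon, and the reductive work-up gives the C-4a aldehyde.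

Step 6
Reactants: 7 (4S)-4-methyl-4-(triethylsilyloxy)hex-5-enal
Product: 8 triethyl{[(3S)-3-methylhept-1-en-6-yn-3-yl]oxy}silane
Conditions: dimethyl (1-diazo-2-oxopropyl)phosphonate, K2CO3, MeOH, 0 °C to rt
Reagents that add atoms: dimethyl (1-diazo-2-oxopropyl)phosphonate, COP(=O)(OC)C(=[N+]=[N-])C(C)=O
Why: Seyferth–Gilbert homologation with the Ohira–Bestmann reagent turns the aldehyde into the terminal alkyne (C-4) under mild carbonate conditions.

Step 7
Reactants: 8 terminal alkyne
Product: 9 methyl (6S)-6-methyl-6-(triethylsilyloxy)oct-7-en-2-ynoate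
Conditions: n-BuLi, THF, −78 °C; ClCO2Me, −78 to 0 °C
Reagents that add atoms: methyl chloroformate, COC(Cl)=O
Why: Lithium acetylide formation and C-acylation install the C-3 ester.

Step 8
Reactants: 10 pent-4-enal
Product: 11 2-methylidenepent-4-enal
Conditions: 37% aq. CH2O, pyrrolidine (10 mol%), EtCO2H (10 mol%), i-PrOH, 45 °C
Reagents that add atoms: formaldehyde, C=O
Why: Organocatalytic Mannich-type α-methylenation (enamine addition to formaldehyde, then amine elimination) installs the C-11 methylidene group.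

Step 9
Reactants: 11 2-methylidenepent-4-enal
Product: 12 (E)-dienyl pinacolboronate 4,4,5,5-tetramethyl-2-[(1E)-3-methylidenehexa-1,5-dien-1-yl]-1,3,2-dioxaborolane
Conditions: Cl2CHB(pin), CrCl2 (6 equiv), LiI (3 equiv), THF, rt
Reagents that add atoms: 2-(dichloromethyl)-4,4,5,5-tetramethyl-1,3,2-dioxaborolane, ClC(Cl)B1OC(C)(C)C(C)(C)O1
Why: Takai–Utimoto chromium-mediated olefination with the gem-dichloromethylboronate gives the E-alkenylboronate through a gem-dichromium reagent.

Step 10
Reactants: 9 ynoate + 4 dioxolane aldehyde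
Product: 14 (12R)-allylic alcohol with Z-enoate, via vinylalane 13 (not isolated)
Conditions: i-Bu2AlH, N-methylmorpholine N-oxide, THF, 0 °C; then 4, 0 °C to rt; aq. potassium sodium tartrate
Reagents that add atoms: none
Why: Vinylalumination: syn conjugate hydroalumination of the ynoate puts Al at C-4 and the vinylalane adds to the aldehyde to give the Baylis–Hillman-type Z-enoate (ester cis to the C-5 chain); Felkin–Anh attack anti to the α-oxygen of 4 sets C-12 as R (anti to C-13–O), and the minor epimer is removed by chromatography.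

Step 11
Reactants: 14 allylic alcohol + 12 (E)-dienyl pinacolboronate (2.5 equiv)
Product: 16 Claisen aldehyde (4aS,11aR; Z-C-4=C-12), via dienyl ether 15 (not isolated)
Conditions: Cu(OAc)2 (20 mol%), Et3N (2 equiv), 4 Å molecular sieves, O2 (1 atm), CH2Cl2, rt; filtration through Et3N-deactivated SiO2; PhMe, 95 °C; used crude
Reagents that add atoms: none
Why: Proposed new method: aerobic Cu(OAc)2-catalysed Chan–Lam-type O-alkenylation of a hindered β-hydroxy-α-alkylidene ester (limiting partner) with a 1,3-dienyl pinacolboronate, relayed into a Claisen rearrangement; boron-to-copper alkenyl transfer to a divalent copper alkoxide, oxidation to trivalent copper and C–O reductive elimination keep the E geometry, and E-dienyl ether 15 then rearranges through a chair with the dioxolane (C-13), the C-5 chain and the C-11 group all equatorial, so the C-12 (R) carbinol configuration is transferred to C-4a (S) and C-11a (R) and C-4=C-12 forms with C-13 cis to the ester; closest known reactions are the copper-promoted coupling of simple alkenyl pinacolboronates or trifluoroborates with unhindered alcohols and the copper-catalysed alkenyl iodide/allyl alcohol coupling–Claisen domino.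

Step 12
Reactants: 16 Claisen aldehyde
Product: 18 trans-4,5-disubstituted α-alkylidene δ-lactone, via hydroxy ester 17 (not isolated)
Conditions: NaBH4, MeOH, −20 °C; then PPTS (cat.), PhMe, 80 °C
Reagents that add atoms: none
Why: Chemoselective borohydride reduction of the aldehyde (before the α-vinyl centre C-11a can epimerise) followed by acid-catalysed lactonisation of the δ-hydroxy ester locks the two alkenyl chains trans on a six-membered ring.

Step 13
Reactants: 18 δ-lactone diene
Product: 19 bicyclic lactone with Z-cyclononene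
Conditions: second-generation Grubbs catalyst (H2IMes)(PCy3)Cl2Ru=CHPh (10 mol%), PhMe (1 mM), 80 °C
Reagents that add atoms: none
Why: Ring-closing olefin metathesis between the allyl terminus and the C-8 vinyl group closes the nine-membered ring; the trans-fused lactone template and the strain of an E-cyclononene favour the Z ring, and the bulky silyl ether keeps the catalyst from loading on the vinyl group, which would otherwise close a seven-membered ring onto the 1,1-disubstituted alkene.

Step 14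
Reactants: 19 bicyclic lactone
Product: 21 butenolide tetraol with Z-cyclononene, via tetraol lactone 20 (not isolated)
Conditions: AcOH/THF/H2O (3:1:1), 45 °C
Reagents that add atoms: none
Why: Acidic hydrolysis removes the acetonide and both silyl ethers, and the freed C-13 hydroxyl, held cis to the carbonyl on the Z-alkylidene, attacks the δ-lactone (intramolecular transesterification) to give the thermodynamically preferred five-membered butenolide and release the C-1 alcohol.

Step 15
Reactants: 21 butenolide tetraol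
Product: 22 target CNP0411123.2
Conditions: VO(acac)2 (5 mol%), t-BuOOH (1.3 equiv), CH2Cl2, 0 °C to rt
Reagents that add atoms: tert-butyl hydroperoxide, CC(C)(C)OO
Why: Vanadium-catalysed hydroxyl-directed epoxidation: the tertiary allylic C-7 hydroxyl delivers oxygen to its own face of the Z-cyclononene (cis selectivity is known for medium-ring Z-allylic alcohols), setting C-8 (R) and C-9 (R), while the electron-poor butenolide and the only homoallylic exocyclic alkene react much more slowly.

## Compound list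

1 | 2,3-O-isopropylidene-D-erythronolactone, (3aR,6aR)-2,2-dimethyldihydrofuro[3,4-d][1,3]dioxol-4(3aH)-one | O1C[C@@H]2[C@@H](OC(C)(C)O2)C1=O | starting material
2 | 2-[(4R,5R)-5-(hydroxymethyl)-2,2-dimethyl-1,3-dioxolan-4-yl]propan-2-ol | OC[C@@H]1[C@@H](OC(C)(C)O1)C(C)(C)O | intermediate
3 | triethyl({(4R,5R)-2,2-dimethyl-5-[2-(triethylsilyloxy)propan-2-yl]-1,3-dioxolan-4-yl}methoxy)silane | CC[Si](CC)(CC)OC[C@@H]1[C@@H](OC(C)(C)O1)C(C)(C)O[Si](CC)(CC)CC | intermediate
4 | (4S,5R)-2,2-dimethyl-5-[2-(triethylsilyloxy)propan-2-yl]-1,3-dioxolane-4-carbaldehyde | O=C[C@@H]1[C@@H](OC(C)(C)O1)C(C)(C)O[Si](CC)(CC)CC | intermediate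
5 | (S)-(+)-linalool, (3S)-3,7-dimethylocta-1,6-dien-3-ol | C=C[C@@](C)(O)CCC=C(C)C | starting material
6 | triethyl{[(3S)-3,7-dimethylocta-1,6-dien-3-yl]oxy}silane | C=C[C@@](C)(O[Si](CC)(CC)CC)CCC=C(C)C | intermediate
7 | (4S)-4-methyl-4-(triethylsilyloxy)hex-5-enal | C=C[C@@](C)(O[Si](CC)(CC)CC)CCC=O | intermediate
8 | triethyl{[(3S)-3-methylhept-1-en-6-yn-3-yl]oxy}silane | C=C[C@@](C)(O[Si](CC)(CC)CC)CCC#C | intermediate
9 | methyl (6S)-6-methyl-6-(triethylsilyloxy)oct-7-en-2-ynoate | C=C[C@@](C)(O[Si](CC)(CC)CC)CCC#CC(=O)OC | intermediate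
10 | pent-4-enal | C=CCCC=O | starting material
11 | 2-methylidenepent-4-enal | C=CCC(=C)C=O | intermediate
12 | 4,4,5,5-tetramethyl-2-[(1E)-3-methylidenehexa-1,5-dien-1-yl]-1,3,2-dioxaborolane | C=CCC(=C)/C=C/B1OC(C)(C)C(C)(C)O1 | intermediate
13 | methyl (2E,6S)-2-[bis(2-methylpropyl)alumanyl]-6-methyl-6-(triethylsilyloxy)octa-2,7-dienoate (ester cis to the C-5 chain; drawn C-bound) | COC(=O)/C(=C\CC[C@](C)(O[Si](CC)(CC)CC)C=C)[Al](CC(C)C)CC(C)C | intermediate
14 | methyl (2Z,6S)-2-[(R)-{(4R,5R)-2,2-dimethyl-5-[2-(triethylsilyloxy)propan-2-yl]-1,3-dioxolan-4-yl}(hydroxy)methyl]-6-methyl-6-(triethylsilyloxy)octa-2,7-dienoate | COC(=O)/C(=C\CC[C@](C)(O[Si](CC)(CC)CC)C=C)[C@@H](O)[C@@H]1[C@@H](OC(C)(C)O1)C(C)(C)O[Si](CC)(CC)CC | intermediate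
15 | methyl (2Z,6S)-2-[(R)-{(4R,5R)-2,2-dimethyl-5-[2-(triethylsilyloxy)propan-2-yl]-1,3-dioxolan-4-yl}{[(1E)-3-methylidenehexa-1,5-dien-1-yl]oxy}methyl]-6-methyl-6-(triethylsilyloxy)octa-2,7-dienoate | COC(=O)/C(=C\CC[C@](C)(O[Si](CC)(CC)CC)C=C)[C@@H](O/C=C/C(=C)CC=C)[C@@H]1[C@@H](OC(C)(C)O1)C(C)(C)O[Si](CC)(CC)CC | intermediate
16 | methyl (2Z)-3-{(4R,5R)-2,2-dimethyl-5-[2-(triethylsilyloxy)propan-2-yl]-1,3-dioxolan-4-yl}-2-[(3S,6S,7R)-7-formyl-3-methyl-8-methylidene-3-(triethylsilyloxy)undeca-1,10-dien-6-yl]prop-2-enoate | O=C[C@@H](C(=C)CC=C)[C@H](CC[C@](C)(O[Si](CC)(CC)CC)C=C)/C(C(=O)OC)=C/[C@@H]1[C@@H](OC(C)(C)O1)C(C)(C)O[Si](CC)(CC)CC | intermediate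
17 | methyl (2Z)-3-{(4R,5R)-2,2-dimethyl-5-[2-(triethylsilyloxy)propan-2-yl]-1,3-dioxolan-4-yl}-2-[(3S,6S,7R)-7-(hydroxymethyl)-3-methyl-8-methylidene-3-(triethylsilyloxy)undeca-1,10-dien-6-yl]prop-2-enoate | OC[C@@H](C(=C)CC=C)[C@H](CC[C@](C)(O[Si](CC)(CC)CC)C=C)/C(C(=O)OC)=C/[C@@H]1[C@@H](OC(C)(C)O1)C(C)(C)O[Si](CC)(CC)CC | intermediate
18 | (3Z,4S,5R)-3-({(4R,5R)-2,2-dimethyl-5-[2-(triethylsilyloxy)propan-2-yl]-1,3-dioxolan-4-yl}methylidene)-5-(hexa-1,5-dien-2-yl)-4-[(3S)-3-methyl-3-(triethylsilyloxy)pent-4-en-1-yl]oxan-2-one | O=C1OC[C@@H](C(=C)CC=C)[C@H](CC[C@](C)(O[Si](CC)(CC)CC)C=C)/C1=C/[C@@H]2[C@@H](OC(C)(C)O2)C(C)(C)O[Si](CC)(CC)CC | intermediate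
19 | (4Z,4aS,7S,8Z,11aR)-4-({(4R,5R)-2,2-dimethyl-5-[2-(triethylsilyloxy)propan-2-yl]-1,3-dioxolan-4-yl}methylidene)-7-methyl-11-methylidene-7-(triethylsilyloxy)-4,4a,5,6,7,10,11,11a-octahydrocyclonona[c]pyran-3(1H)-one | O=C1OC[C@H]2C(=C)C/C=C\[C@@](C)(O[Si](CC)(CC)CC)CC[C@@H]2/C1=C/[C@@H]3[C@@H](OC(C)(C)O3)C(C)(C)O[Si](CC)(CC)CC | intermediate
20 | (4Z,4aS,7S,8Z,11aR)-7-hydroxy-7-methyl-11-methylidene-4-[(2R,3R)-2,3,4-trihydroxy-4-methylpentylidene]-4,4a,5,6,7,10,11,11a-octahydrocyclonona[c]pyran-3(1H)-one | O=C1OC[C@H]2C(=C)C/C=C\[C@@](C)(O)CC[C@@H]2/C1=C/[C@H]([C@@H](O)C(C)(C)O)O | intermediate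
21 | (5R)-5-[(1R)-1,2-dihydroxy-2-methylpropyl]-3-[(1S,2R,5Z,7S)-7-hydroxy-2-(hydroxymethyl)-7-methyl-3-methylidenecyclonon-5-en-1-yl]furan-2(5H)-one | C=C1C/C=C\[C@@](C)(O)CC[C@H](C2=C[C@H]([C@@H](O)C(C)(C)O)OC2=O)[C@H]1CO | intermediate
22 | (5R)-5-[(1R)-1,2-dihydroxy-2-methylpropyl]-3-[(1R,2S,5S,6R,9R)-2-hydroxy-6-(hydroxymethyl)-2-methyl-7-methylidene-10-oxabicyclo[7.1.0]decan-5-yl]furan-2(5H)-one (CNP0411123.2) | C=C1C[C@H]2O[C@H]2[C@@](C)(O)CC[C@H](C2=C[C@H]([C@@H](O)C(C)(C)O)OC2=O)[C@H]1CO | target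

## Step count and risks

Total steps: 15. Longest linear sequence: 10 steps (5 → 22; steps 4–7 and 10–15).

Steps most likely to fail:

**Step 11 (proposed new O-dienylation/Claisen).** The secondary alcohol is hindered, the boronate can protodeboronate or homocouple, and the dienyl ether is acid-labile. Fallback with known chemistry, setting out from 14 and returning at 18: commercial 3-chloro-2-(chloromethyl)prop-1-ene is mono-vinylated (CH2=CHMgBr, CuI cat., THF) to 2-(chloromethyl)penta-1,4-diene F1, whose Grignard reagent (Mg, THF) is carboxylated with CO2 to 3-methylidenehex-5-enoic acid F2. Alcohol 14 is esterified with F2 (DCC, DMAP, CH2Cl2) to the allylic ester F3. Ireland–Claisen rearrangement (LiN(i-Pr)2, Me3SiCl, THF/DMPU, −78 °C to rt) through the Z(O)-enolate and the same all-equatorial chair gives the γ,δ-unsaturated acid F4 with the same C-4a/C-11a configuration. Reduction of its carboxyl group via the isobutyl carbonic anhydride (i-BuOCOCl, N-methylmorpholine; NaBH4) gives 17, which lactonises to 18 as in step 12.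

**Step 13 (nine-membered ring closure).** Risks are oligomerisation, slow engagement of the vinyl group next to the silyloxy quaternary carbon, and seven-membered closure onto the methylidene group. Fallback, setting out from 18 and returning at 21: both silyl ethers are removed first (HF·pyridine, THF, 0 °C) to give the lactone diol F5, so that the free tertiary allylic hydroxyl, known to accelerate metathesis at the adjacent vinyl group, replaces the bulky silyl ether while the lactone template is kept. Ring-closing metathesis of F5 (same catalyst, PhMe, high dilution) gives the bicyclic diol F6, and AcOH/THF/H2O then removes the acetonide and effects the lactone switch to 21.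

**Step 15 (directed epoxidation).** The C-1 hydroxyl is homoallylic to the exocyclic alkene and could divert the vanadium reagent. Fallback, setting out from 21 and returning at 22: the primary alcohol is silylated selectively (t-BuMe2SiCl, imidazole, CH2Cl2, 0 °C) to the silyl ether F7, which leaves the tertiary C-7 hydroxyl as the only hydroxyl that is allylic or homoallylic to an alkene. VO(acac)2/t-BuOOH epoxidation of F7 gives the epoxy silyl ether F8, and Bu4NF buffered with AcOH (THF, 0 °C) releases 22.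

## Further compounds

F1 | step 11 | 2-(chloromethyl)penta-1,4-diene | C=CCC(=C)CCl
F2 | step 11 | 3-methylidenehex-5-enoic acid | C=CCC(=C)CC(=O)O
F3 | step 11 | methyl (2Z,6S)-2-[(R)-{(4R,5R)-2,2-dimethyl-5-[2-(triethylsilyloxy)propan-2-yl]-1,3-dioxolan-4-yl}(3-methylidenehex-5-enoyloxy)methyl]-6-methyl-6-(triethylsilyloxy)octa-2,7-dienoate | COC(=O)/C(=C\CC[C@](C)(O[Si](CC)(CC)CC)C=C)[C@@H](OC(=O)CC(=C)CC=C)[C@@H]1[C@@H](OC(C)(C)O1)C(C)(C)O[Si](CC)(CC)CC
F4 | step 11 | methyl (2Z)-2-[(3S,6S,7R)-7-carboxy-3-methyl-8-methylidene-3-(triethylsilyloxy)undeca-1,10-dien-6-yl]-3-{(4R,5R)-2,2-dimethyl-5-[2-(triethylsilyloxy)propan-2-yl]-1,3-dioxolan-4-yl}prop-2-enoate | OC(=O)[C@@H](C(=C)CC=C)[C@H](CC[C@](C)(O[Si](CC)(CC)CC)C=C)/C(C(=O)OC)=C/[C@@H]1[C@@H](OC(C)(C)O1)C(C)(C)O[Si](CC)(CC)CC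
F5 | step 13 | (3Z,4S,5R)-5-(hexa-1,5-dien-2-yl)-4-[(3S)-3-hydroxy-3-methylpent-4-en-1-yl]-3-({(4R,5R)-5-(2-hydroxypropan-2-yl)-2,2-dimethyl-1,3-dioxolan-4-yl}methylidene)oxan-2-one | O=C1OC[C@@H](C(=C)CC=C)[C@H](CC[C@](C)(O)C=C)/C1=C/[C@@H]2[C@@H](OC(C)(C)O2)C(C)(C)O
F6 | step 13 | (4Z,4aS,7S,8Z,11aR)-7-hydroxy-4-({(4R,5R)-5-(2-hydroxypropan-2-yl)-2,2-dimethyl-1,3-dioxolan-4-yl}methylidene)-7-methyl-11-methylidene-4,4a,5,6,7,10,11,11a-octahydrocyclonona[c]pyran-3(1H)-one | O=C1OC[C@H]2C(=C)C/C=C\[C@@](C)(O)CC[C@@H]2/C1=C/[C@@H]3[C@@H](OC(C)(C)O3)C(C)(C)O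
F7 | step 15 | (5R)-3-[(1S,2R,5Z,7S)-2-({[tert-butyl(dimethyl)silyl]oxy}methyl)-7-hydroxy-7-methyl-3-methylidenecyclonon-5-en-1-yl]-5-[(1R)-1,2-dihydroxy-2-methylpropyl]furan-2(5H)-one | C=C1C/C=C\[C@@](C)(O)CC[C@H](C2=C[C@H]([C@@H](O)C(C)(C)O)OC2=O)[C@H]1CO[Si](C)(C)C(C)(C)C
F8 | step 15 | tert-butyldimethylsilyl ether of 22 at the primary (C-1) hydroxyl | C=C1C[C@H]2O[C@H]2[C@@](C)(O)CC[C@H](C2=C[C@H]([C@@H](O)C(C)(C)O)OC2=O)[C@H]1CO[Si](C)(C)C(C)(C)C
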